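**Compound numbers used throughout:** 1 pentane-2,4-dione; 2 ethyl hexanoate; 3 undecane-2,4,6-trione; 4 2-methyl-6-pentyl-4H-pyran-4-one; 5 di-tert-butyl dicarbonate; 6 tert-butyl 2-(4-oxo-6-pentyl-4H-pyran-2-yl)acetate; 7 ring-opened magnesium chelate; 8 tert-butyl 2,4-dihydroxy-6-pentylbenzoate; 9 olivetol; 10 1,3-dimethoxy-5-pentylbenzene; 11 2-bromo-1,5-dimethoxy-3-pentylbenzene; 12 2,4-dimethoxy-6-pentylbenzoic acid; 13 2,4-dimethoxy-6-pentylbenzoyl chloride; 14 hydroxy depside tert-butyl ester; 15 methoxy depside tert-butyl ester; 16 planaic acid.

## Analysis of the target

Planaic acid (16) is a para-depside: two benzene rings joined by one aryl ester, with no stereocentre, so only regiochemistry has to be controlled. Ring A is a 2,4-dimethoxy-6-pentylbenzoyl group and ring B a 4-acyloxy-2-methoxy-6-pentylbenzoic acid; both have the carbon skeleton of a pentyl-substituted resorcylic acid and differ only in how the oxygens are capped. The sensitive group is the depside ester, which hydroxide or alkoxide cleaves, so the carboxyl of ring B must be freed without nucleophilic base. The free acid sits between two ortho substituents on an electron-rich ring and can decarboxylate in hot acid. The difficulties are to tell the two oxygens of ring B apart (methyl at C2, acyl at C4) and to make the ester from a di-ortho-substituted acyl donor. The strategy rests on ring B, numbered from the carboxyl-bearing carbon C1, which has oxygen at C2 and C4 and pentyl at C6, the pattern obtained when a linear 3,5,7-tricarbonyl ester chain is folded so that its C2 joins its C7. A 4-pyrone with an acetate arm on one α-carbon and the pentyl group on the other holds these atoms in stable form; its ring oxygen becomes the C2 oxygen and its carbonyl oxygen the C4 oxygen, and the two phenols that result are unequal (one hydrogen-bonded to the ester, one free).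

## Retrosynthetic reasoning

16 ⇒ 15. The last bond cut is the oxygen–tert-butyl bond of the ring B ester. A tert-butyl ester is chosen because it falls to acid, which leaves the aryl ester and the three methyl ethers alone. An ester removable only by nucleophilic base would take the depside bond with it.

15 ⇒ 14. The O–CH3 bond at C2 of ring B is cut. Methylation is placed after acylation, so that the two phenols of ring B are told apart by reactivity alone and no protecting group is needed. The forward step has to alkylate a hydrogen-bonded phenol without harming the aryl ester.

14 ⇒ 8 + 13. The depside C(=O)–O bond is cut. This is the convergent cut; it divides the molecule into two pieces of similar size, and it relies on the free C4 phenol of 8 being acylated before the C2 phenol, which is chelated to the ester and shielded by the tert-butyl group. The acyl donor 13 is hindered, so an activated chloride and nucleophilic catalysis are planned.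

13 ⇒ 12 ⇒ 11 ⇒ 10 ⇒ 9. Ring A is not built; its arene is bought as olivetol 9. The carboxyl carbon is cut from the ring and traced to a bromine–lithium exchange on 11. Bromide 11 in turn comes from electrophilic bromination of dimethyl ether 10 at the position para to one methoxy group and ortho to the other. Directed lithiation of 10 would instead go between the two methoxy groups and give the wrong acid, which is why the halogen route is used.

8 ⇒ 6. Ring B is cut between C1 and C6. Cutting here, and not at an aryl–oxygen or aryl–carboxyl bond, turns the whole ring, carboxyl included, into one chain with oxygen on every second carbon, so no substitution chemistry on an arene and no regiochemical choice is left. The free chain would condense with itself in several ways and is therefore not isolated. It is released from pyrone 6, in which the two central carbonyls are tied up as ring oxygen and ring carbonyl. The forward reaction opens 6 with a magnesium alkoxide to chelate 7 and folds it so that the carbon between ester and ketone attacks the pentyl-bearing carbon; aromatisation then makes the closure irreversible. The gain is one ring, one skeletal bond and two phenols of different character.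

6 ⇒ 4 + 5. The bond between the arm methylene and the ester carbonyl is cut. The methyl group of 4 is a vinylogous α-position, and its lithio derivative is trapped with 5, which delivers the tert-butyl ester needed at the end of the route. The forward step must choose the methyl group over the first methylene of the pentyl chain, the only other site of similar acidity.

4 ⇒ 3 ⇒ 1 + 2. The ring C–O bond of 4 is cut to triketone 3; whichever terminal carbonyl oxygen closes, the same pyrone results. Triketone 3 is cut between C5 and C6 into the terminal carbanion of 1 and the acyl group of 2, both bulk chemicals.

## Alternatives that were turned down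

Alternative 1: The target is traced to its benzyl ester A1, benzyl 4-[(2,4-dimethoxy-6-pentylbenzoyl)oxy]-2-methoxy-6-pentylbenzoate, and ring A of A1 is cut at C3–C4 and C5–C6. C4 and C5 then come from 1,1-dimethoxyethene A3, and the other four ring carbons from a 2-pyrone that already carries the depside ester, benzyl 2-methoxy-4-[(4-methoxy-6-oxo-2-pentyl-6H-pyran-3-carbonyl)oxy]-6-pentylbenzoate A2. In the forward direction A2 reacts as an electron-poor diene with A3 in an inverse-demand (4+2) cycloaddition. The bridged lactone loses its one-carbon bridge by decarboxylative cycloreversion, and elimination of one methoxy group gives A1. Hydrogenolysis of A1 would then give 16. In its favour, the polarity of the partners fixes the regiochemistry, and both ring A oxygens arrive methylated. The final deprotection of A1 is neutral, and on that point this plan is stronger than the acidolysis that ends the chosen route. Against it, the methoxy group on the pyrone of A2 donates into the diene, and the terminus that must bond carries the pentyl group next to the ester, so heat would be needed. At such temperatures the strongly nucleophilic A3 can attack the activated aryl ester or the lactone carbonyl, and the alcohol released on aromatisation can transesterify the depside bond of A1. A2 itself needs a multi-step synthesis ending in a hindered acylation, and ring B must still be supplied with its oxygens differentiated. By comparison, the chosen strategy applies its ring transformation early, to the small and cheap pyrone 6, where a failure costs little, and it keeps the assembled depside away from hot nucleophiles.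

Alternative 2: Ring B is supplied as benzyl 4-hydroxy-2-methoxy-6-pentylbenzoate A4, and A4 is cut at C1–C2 and C5–C6. C1 and C6 come from benzyl oct-2-ynoate A6, and C2 to C5 from 1-methoxy-3-(trimethylsilyloxy)cyclohexa-1,3-diene A5. In the forward direction A5 and A6 combine in a (4+2) cycloaddition to a bicyclo[2.2.2]octadiene, which expels its saturated two-carbon bridge (Alder–Rickert cycloreversion). Desilylation on work-up gives A4. In its favour, the nucleophilic diene terminus of A5 bonds to the β-carbon of A6, so the methoxy group lands ortho to the ester and the two oxygens of ring B emerge already differentiated. On this point, and on step count for ring B, it is stronger than the chosen strategy, which obtains two free phenols in 8 and spends steps 9 and 10 on telling them apart. Against it, the β-alkyl ynoate A6 is a sluggish dienophile and the adduct has a methoxy-bearing bridgehead. Both cycloaddition and cycloreversion need temperatures at which a silyl dienol ether such as A5 isomerises and polymerises. A5 and A6 must each be prepared. By comparison, the chosen strategy offers ionic steps at or below the boiling point of the alcohol solvent from bulk chemicals, a reliable differentiation of the phenols by chelation, and a tert-butyl ester orthogonal to the depside from the start.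

Alternative 3: The depside C(=O)–O bond and the C1–C6 bond of ring A are cut in one operation in benzyl 4-[(2,4-dihydroxy-6-pentylbenzoyl)oxy]-2-methoxy-6-pentylbenzoate A7. This leads to 6-(2,4-dioxononyl)-2,2-dimethyl-4H-1,3-dioxin-4-one A8 and the ring B phenol A4. In the forward direction, heating A8 with A4 unmasks an acylketene by cycloreversion, and the phenol captures it as an aryl triketo ester. Amine base followed by mineral acid in the same flask folds this ester by aldol closure to A7. In its favour, this is the most convergent plan, and it forms the ester without a hindered acyl chloride; on convergence and on the ester formation it is stronger than the chosen route. Against it, an aryl ester of a tricarbonyl acid carries a phenoxide leaving group, so lactonisation with expulsion of A4 and the Claisen fold compete with the aldol far more than with an alkyl ester. A phenol is also a weaker ketene trap than an alcohol. A8 needs its own multi-step synthesis and A4 must still be made. After A7 is reached, both ring A phenols of A7, one of them chelated, must be methylated under base next to the aryl ester. By comparison, the chosen strategy performs the same kind of fold on a tert-butyl ester, where the leaving-group paths are shut, and makes the depside bond by an ordinary acylation.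

Key step: step 4

Remark: in anhydrous methanolic Mg(OMe)2 the ring-opened chain of step 4 is taken to carry C7 as its methyl enol ether (7), which is the 3,5,7-trioxo ester with its terminal carbonyl masked; both double-bond isomers of 7 would close to the same product and the E isomer is drawn.

## Route

Step 1
Reactants: 1 pentane-2,4-dione; 2 ethyl hexanoate
Product: 3 undecane-2,4,6-trione
Conditions: 1 (2.0 equiv), LiN(iPr)2 (4.0 equiv), THF, −78 to 0 °C; then 2 (1.0 equiv), 0 °C to rt; aq. HCl
Reagents that add atoms: none
Why: Hauser–Harris acylation of a 1,3-diketone dianion: the terminal carbanion is the more nucleophilic site and attacks the ester in a Claisen-type condensation. The triketone formed is more acidic than 1 and is deprotonated by the second equivalent of dianion, which is why two equivalents are used.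

Step 2
Reactants: 3 undecane-2,4,6-trione
Product: 4 2-methyl-6-pentyl-4H-pyran-4-one
Conditions: conc. H2SO4, 0 °C to rt; ice
Reagents that add atoms: none
Why: Acid-mediated cyclodehydration of a 1,3,5-triketone: the enol oxygen of one terminal carbonyl adds to the other, and loss of water gives the 4-pyrone. Either terminal oxygen gives the same ring, and strong acid favours O-closure over the carbocyclic aldol.

Step 3
Reactants: 4 2-methyl-6-pentyl-4H-pyran-4-one; 5 di-tert-butyl dicarbonate
Product: 6 tert-butyl 2-(4-oxo-6-pentyl-4H-pyran-2-yl)acetate
Conditions: LiN(iPr)2 (2.2 equiv), THF, −78 °C; then 5 (1.05 equiv), −78 °C; aq. NH4Cl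
Reagents that add atoms: none
Why: Lateral (vinylogous) lithiation of the 2-methyl group followed by C-acylation with the dicarbonate, as practised on 2,6-dimethyl-4-pyrone and on methyl azines. Kinetic deprotonation by the hindered amide should favour the primary methyl over the methylene of the pentyl chain, and the second equivalent of base takes up the more acidic product so that it cannot quench lithiated 4.

Step 4
Reactants: 6 tert-butyl 2-(4-oxo-6-pentyl-4H-pyran-2-yl)acetate
Product: 8 tert-butyl 2,4-dihydroxy-6-pentylbenzoate, via ring-opened magnesium chelate 7 (not isolated)
Conditions: Mg(OMe)2 (3 equiv), MeOH, reflux; then 1 M aq. HCl, 0 °C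
Reagents that add atoms: none
Why: Magnesium-bound methoxide adds to the pentyl-bearing α-carbon of the pyrone (the other α-carbon is deactivated once the acidic arm is deprotonated), and β-elimination of the ring oxygen opens the ring to chelate 7, a 3,5-dioxo ester whose C7 is a methyl enol ether. The magnesium ion holds the 3,5-dioxo unit as a planar Z-enolate, which brings C2 and C7 to the same side of the chain. C2, the carbon between ester and ketone, then adds to C7 and methanol is lost: a 6-endo-trig addition–elimination at the vinylogous ester (a 6-(enolexo)-exo-trig aldol if adventitious water has freed the C7 ketone). Tautomerisation of the cyclohexadienone gives the benzene ring, so the C1–C6 bond of ring B is the one skeletal bond made and the closure is irreversible. The closest known reaction type is the base-induced opening of (4-oxo-4H-pyran-2-yl)acetates and of 4-pyrones in general to polyketone chelates, with aldol reclosure to resorcylates. No stereocentre is formed. The step needs this fold to beat the Claisen fold (C6 onto the ester carbon) and lactonisation to a 4-hydroxy-2-pyrone: magnesium chelation keeps the β-keto ester terminus as its enolate, which makes C2 the nucleophile and the ester carbon a poor electrophile, C6 of 7 is a vinylic carbon that cannot act as the Claisen nucleophile, and the tert-butyl ester is a poor acyl donor that resists exchange by methoxide. The pyrone oxygen ends as the chelated C2 phenol and the pyrone carbonyl as the free C4 phenol, which is the difference used in steps 9 and 10.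

Step 5
Reactants: 9 olivetol
Product: 10 1,3-dimethoxy-5-pentylbenzene
Conditions: MeI, K2CO3, acetone, reflux
Reagents that add atoms: iodomethane, CI
Why: Williamson etherification of both phenols; under carbonate in acetone O-alkylation of resorcinols dominates over C-alkylation.

Step 6
Reactants: 10 1,3-dimethoxy-5-pentylbenzene
Product: 11 2-bromo-1,5-dimethoxy-3-pentylbenzene
Conditions: NBS (1.0 equiv), MeCN, 0 °C
Reagents that add atoms: N-bromosuccinimide, O=C1CCC(=O)N1Br
Why: Electrophilic aromatic bromination at the position para to one methoxy group and ortho to the other; the position between the two methoxy groups is doubly flanked and lacks para activation. One equivalent at low temperature limits dibromination.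

Step 7
Reactants: 11 2-bromo-1,5-dimethoxy-3-pentylbenzene
Product: 12 2,4-dimethoxy-6-pentylbenzoic acid
Conditions: n-BuLi, THF, −78 °C; CO2; aq. HCl
Reagents that add atoms: carbon dioxide, O=C=O
Why: Bromine–lithium exchange gives the aryllithium at the brominated carbon only, and carboxylation follows; the halogen fixes a regiochemistry that direct lithiation of 10 would not give.

Step 8
Reactants: 12 2,4-dimethoxy-6-pentylbenzoic acid
Product: 13 2,4-dimethoxy-6-pentylbenzoyl chloride
Conditions: (COCl)2, DMF (cat.), CH2Cl2, 0 °C to rt
Reagents that add atoms: oxalyl chloride, O=C(Cl)C(Cl)=O
Why: Acid chloride formation through the chloroiminium species from DMF; the neutral conditions spare the methyl ethers, and the chloride is used crude.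

Step 9
Reactants: 8 tert-butyl 2,4-dihydroxy-6-pentylbenzoate; 13 2,4-dimethoxy-6-pentylbenzoyl chloride
Product: 14 tert-butyl 4-[(2,4-dimethoxy-6-pentylbenzoyl)oxy]-2-hydroxy-6-pentylbenzoate
Conditions: 13 (1.05 equiv), Et3N, DMAP (cat.), CH2Cl2, 0 °C to rt
Reagents that add atoms: none
Why: Acylation of a phenol with nucleophilic catalysis; the C4 phenol is free and unhindered, whereas the C2 phenol is hydrogen-bonded to the ester carbonyl and shielded by the tert-butyl group, as in the selective 4-O-acylation of 2,4-dihydroxybenzoates. The acylpyridinium ion overcomes the hindrance of the di-ortho-substituted acyl donor.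

Step 10
Reactants: 14 tert-butyl 4-[(2,4-dimethoxy-6-pentylbenzoyl)oxy]-2-hydroxy-6-pentylbenzoate
Product: 15 tert-butyl 4-[(2,4-dimethoxy-6-pentylbenzoyl)oxy]-2-methoxy-6-pentylbenzoate
Conditions: MeI (excess), K2CO3, acetone, reflux
Reagents that add atoms: iodomethane, CI
Why: Williamson etherification of the remaining, chelated phenol. Anhydrous carbonate is not nucleophilic enough to attack the di-ortho-substituted aryl ester, and the phenoxide is meta to the acyloxy group, so intramolecular acyl transfer is impossible.

Step 11
Reactants: 15 tert-butyl 4-[(2,4-dimethoxy-6-pentylbenzoyl)oxy]-2-methoxy-6-pentylbenzoate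
Product: 16 planaic acid
Conditions: CF3CO2H, CH2Cl2, 0 °C to rt
Reagents that add atoms: none
Why: Acidolysis of the tert-butyl ester by alkyl–oxygen cleavage through the tert-butyl cation; the aryl ester and the methyl ethers are inert to anhydrous acid at this temperature, and the low temperature avoids protodecarboxylation.

## Compound list

1 | pentane-2,4-dione | CC(=O)CC(C)=O | starting material
2 | ethyl hexanoate | CCCCCC(=O)OCC | starting material
3 | undecane-2,4,6-trione | CCCCCC(=O)CC(=O)CC(C)=O | intermediate
4 | 2-methyl-6-pentyl-4H-pyran-4-one | CCCCCC1=CC(=O)C=C(C)O1 | intermediate
5 | di-tert-butyl dicarbonate | CC(C)(C)OC(=O)OC(=O)OC(C)(C)C | starting material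
6 | tert-butyl 2-(4-oxo-6-pentyl-4H-pyran-2-yl)acetate | CCCCCC1=CC(=O)C=C(CC(=O)OC(C)(C)C)O1 | intermediate
7 | tert-butyl (6E)-7-methoxy-3,5-dioxododec-6-enoate, present as its magnesium chelate (C7 methyl enol ether of tert-butyl 3,5,7-trioxododecanoate; neutral ligand drawn) | CCCCC/C(OC)=C\C(=O)CC(=O)CC(=O)OC(C)(C)C | intermediate
8 | tert-butyl 2,4-dihydroxy-6-pentylbenzoate | CCCCCc1cc(O)cc(O)c1C(=O)OC(C)(C)C | intermediate
9 | olivetol (5-pentylbenzene-1,3-diol) | CCCCCc1cc(O)cc(O)c1 | starting material
10 | 1,3-dimethoxy-5-pentylbenzene | CCCCCc1cc(OC)cc(OC)c1 | intermediate
11 | 2-bromo-1,5-dimethoxy-3-pentylbenzene | CCCCCc1cc(OC)cc(OC)c1Br | intermediate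
12 | 2,4-dimethoxy-6-pentylbenzoic acid | CCCCCc1cc(OC)cc(OC)c1C(=O)O | intermediate
13 | 2,4-dimethoxy-6-pentylbenzoyl chloride | CCCCCc1cc(OC)cc(OC)c1C(Cl)=O | intermediate
14 | tert-butyl 4-[(2,4-dimethoxy-6-pentylbenzoyl)oxy]-2-hydroxy-6-pentylbenzoate | CCCCCc1cc(OC(=O)c2c(CCCCC)cc(OC)cc2OC)cc(O)c1C(=O)OC(C)(C)C | intermediate
15 | tert-butyl 4-[(2,4-dimethoxy-6-pentylbenzoyl)oxy]-2-methoxy-6-pentylbenzoate | CCCCCc1cc(OC(=O)c2c(CCCCC)cc(OC)cc2OC)cc(OC)c1C(=O)OC(C)(C)C | intermediate
16 | planaic acid, 4-[(2,4-dimethoxy-6-pentylbenzoyl)oxy]-2-methoxy-6-pentylbenzoic acid | CCCCCc1cc(OC(=O)c2c(CCCCC)cc(OC)cc2OC)cc(OC)c1C(=O)O | target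

## Step count and least certain steps

Total step count: 11. Longest linear sequence: 7 steps (1, 2, 3, 4, 9, 10, 11); the ring A branch (5, 6, 7, 8) joins at step 9 and is of equal length when counted through to 16.

**Step 4 (key step).** Four processes are the most likely to go wrong:
- closure of the opened chain in the Claisen sense or by lactonisation instead of the intended fold;
- exchange of the tert-butyl ester for a methyl ester by methoxide while the chain is still a β-keto ester;
- retro-Claisen fragmentation of the polycarbonyl chain;
- stalling of the ring opening, because the acidic arm is deprotonated first and the anionic pyrone resists methoxide.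

All four arise because the opened chain is a polyfunctional electrophile and nucleophile at once, and only the masking of C7, the bulk of the ester and magnesium chelation of the ester terminus discriminate between its modes. Addition of methoxide at the arm-bearing ring carbon is a further possibility; it would leave the C2 oxygen methylated, which does no harm to the route, since acylation of that material leads to 15 directly.

Fallback: ring B is taken from an intact arene instead of being built. Olivetol 9 is carboxylated ortho to a phenol with MeOMgOCO2Me in DMF at about 120 °C to give 2,4-dihydroxy-6-pentylbenzoic acid F1. F1 is esterified at the carboxyl group with O-tert-butyl-N,N'-diisopropylisourea in CH2Cl2 at room temperature, and the route is rejoined at 8.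

**Step 3.** Lithiation may leak to the first methylene of the pentyl chain, since both sites are vinylogous α-positions of the same pyrone. Proton transfer from the more acidic product to lithiated 4, or a second carboxylation of the product anion, may also lower conversion.

Fallback: the ester carbon is introduced before the pentyl chain exists, so that no choice of site remains. The dianion of 1 (LiN(iPr)2, THF) is carboxylated at its terminal carbon with 5 to give tert-butyl 3,5-dioxohexanoate F2. The trianion of F2 (three equivalents of LiN(iPr)2, used in excess) is acylated at the remaining methyl group with 2 to give tert-butyl 3,5,7-trioxododecanoate F3. F3 is folded with Cs2CO3 in MeOH followed by cold dilute HCl, and the route is rejoined at 8. This gives up the storable pyrone but keeps the same ring-closing bond.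

**Step 9.** Acyl transfer from the di-ortho-substituted chloride may be slow. Forcing it would erode the preference for the free phenol (acylation at the chelated phenol, double acylation) and let the chloride hydrolyse.

Fallback: the oxygens are differentiated before the coupling. Starting from 8, the free phenol is benzylated (BnBr, K2CO3, acetone) to give tert-butyl 4-(benzyloxy)-2-hydroxy-6-pentylbenzoate F4. F4 is methylated (MeI, K2CO3, DMF) to give tert-butyl 4-(benzyloxy)-2-methoxy-6-pentylbenzoate F5. Hydrogenolysis of F5 (H2, Pd/C, EtOAc) gives tert-butyl 4-hydroxy-2-methoxy-6-pentylbenzoate F6. The sodium phenoxide of F6 (NaH, THF) is acylated with 13, where no selectivity is needed and forcing is harmless, and the route is rejoined at 15. Step 10 is then no longer needed.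

**Step 10.** Alkylation of the hydrogen-bonded, hindered phenoxide may be slow. During long heating, carbonate or the phenoxide may cleave the depside ester or transfer its acyl group.

Fallback: the ether is made from 14 by Mitsunobu condensation with MeOH (PPh3, diisopropyl azodicarboxylate, THF, 0 °C to rt). This avoids carbonate base and a free phenoxide and rejoins the route at 15; it makes no new compound (F0).

## Further compounds

F1 | step 4 | 2,4-dihydroxy-6-pentylbenzoic acid (olivetolic acid) | CCCCCc1cc(O)cc(O)c1C(=O)O
F2 | step 3 | tert-butyl 3,5-dioxohexanoate | CC(=O)CC(=O)CC(=O)OC(C)(C)C
F3 | step 3 | tert-butyl 3,5,7-trioxododecanoate | CCCCCC(=O)CC(=O)CC(=O)CC(=O)OC(C)(C)C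
F4 | step 9 | tert-butyl 4-(benzyloxy)-2-hydroxy-6-pentylbenzoate | CCCCCc1cc(OCc2ccccc2)cc(O)c1C(=O)OC(C)(C)C
F5 | step 9 | tert-butyl 4-(benzyloxy)-2-methoxy-6-pentylbenzoate | CCCCCc1cc(OCc2ccccc2)cc(OC)c1C(=O)OC(C)(C)C
F6 | step 9 | tert-butyl 4-hydroxy-2-methoxy-6-pentylbenzoate | CCCCCc1cc(O)cc(OC)c1C(=O)OC(C)(C)C
F0 | step 10 | none | none
A1 | alternative 1 | benzyl 4-[(2,4-dimethoxy-6-pentylbenzoyl)oxy]-2-methoxy-6-pentylbenzoate | CCCCCc1cc(OC(=O)c2c(CCCCC)cc(OC)cc2OC)cc(OC)c1C(=O)OCc1ccccc1
A2 | alternative 1 | benzyl 2-methoxy-4-[(4-methoxy-6-oxo-2-pentyl-6H-pyran-3-carbonyl)oxy]-6-pentylbenzoate | CCCCCC1=C(C(=O)Oc2cc(OC)c(C(=O)OCc3ccccc3)c(CCCCC)c2)C(OC)=CC(=O)O1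
A3 | alternative 1 | 1,1-dimethoxyethene | C=C(OC)OC
A4 | alternative 2 | benzyl 4-hydroxy-2-methoxy-6-pentylbenzoate | CCCCCc1cc(O)cc(OC)c1C(=O)OCc1ccccc1
A5 | alternative 2 | 1-methoxy-3-(trimethylsilyloxy)cyclohexa-1,3-diene | COC1=CC(O[Si](C)(C)C)=CCC1
A6 | alternative 2 | benzyl oct-2-ynoate | CCCCCC#CC(=O)OCc1ccccc1
A7 | alternative 3 | benzyl 4-[(2,4-dihydroxy-6-pentylbenzoyl)oxy]-2-methoxy-6-pentylbenzoate | CCCCCc1cc(OC(=O)c2c(CCCCC)cc(O)cc2O)cc(OC)c1C(=O)OCc1ccccc1
A8 | alternative 3 | 6-(2,4-dioxononyl)-2,2-dimethyl-4H-1,3-dioxin-4-one | CCCCCC(=O)CC(=O)CC1=CC(=O)OC(C)(C)O1
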